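**Plan**

1. Numbering follows the longipinane skeleton: C1 ketone, C2, C3 (Me), C4 and C11 bridgeheads, C5 (H), C6 (CMe2), C7 and C8 carbinols, C9, C10 (Me). All intermediates carry the cage centres in the configuration of the target.
2. Retrosynthesis cuts, in order: the two ester C–O bonds; C7–C8 (opens the cycloheptane); C5–C6 (tethered Reformatsky onto a cyclobutanone); C4–C5 together with C10–C11 (intramolecular vinylketene–alkene [2+2]); C3–C4 (conjugate addition).
3. Forward: acyclic dienoic acid → cyclobutane and six-membered ring in one step (bicyclo[3.1.1]heptan-6-one, exocyclic methylene as latent C1 ketone) → temporary eight-membered lactone → seven-membered carbocycle → C1 ketone → diangelate.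
4. Enabling feature: C5 and C10 are the two one-carbon bridges of the bicyclo[3.1.1]heptane. Their substituents that point away from the C1–C2–C3 bridge (C6 and C9) are cis-1,3 on the cyclobutane and about 3 Å apart, so an O8–C7 ester tether and then the C7–C8 bond close without strain; quaternary C6 leaves the C7 acyl group without α-hydrogen.
5. Stereochemistry: C3 from rhodium/(S)-BINAP conjugate addition; C4, C10, C11 from the [2+2] (E-alkene, face chosen by C3–Me); C5 from the tether; C8 from (+)-sparteine and C7 from (S)-CBS. Both carbinol centres are reagent-controlled because C5, C6, C9 and C10 lie in a local mirror plane of the cage, so the substrate cannot tell (7S,8S) from (7R,8R).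

Key step: step 13

**Step 1**
Reactants: 1 tert-butyl(but-3-yn-1-yloxy)dimethylsilane
Product: 3 tert-butyldimethyl{[(3E)-3-methyl-4-(4,4,5,5-tetramethyl-1,3,2-dioxaborolan-2-yl)but-3-en-1-yl]oxy}silane, via dimethylalkenylalane 2 (not isolated)
Conditions: Me3Al, Cp2ZrCl2 (20 mol %), CH2Cl2, 0 °C to rt; then i-PrOBpin, −20 °C to rt
Reagents that add atoms: trimethylaluminium C[Al](C)C; 2-isopropoxy-4,4,5,5-tetramethyl-1,3,2-dioxaborolane CC(C)OB1OC(C)(C)C(C)(C)O1
Why: Negishi zirconium-catalysed syn-carboalumination puts methyl on the internal carbon and the metal cis to it, and aluminium-to-boron exchange keeps the E geometry that later places C10–Me syn to the three-carbon bridge.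

**Step 2**
Reactants: 3 alkenyl pinacol boronate; 4 (E)-pent-3-en-2-one
Product: 5 (4R,5E)-8-(tert-butyldimethylsilyloxy)-4,6-dimethyloct-5-en-2-one
Conditions: [Rh(cod)OH]2 (2 mol %), (S)-BINAP, KOH (0.5 equiv), dioxane/H2O (10:1), 40 °C
Reagents that add atoms: none
Why: Hayashi–Miyaura rhodium-catalysed asymmetric 1,4-addition of the alkenylboronate, in which (S)-BINAP is expected to deliver the alkenyl group to the αsi face of the E-enone (the face it selects on cyclohex-2-enone) and so set C3 as R.

**Step 3**
Reactants: 5 ketone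
Product: 6 ethyl (2E,5R,6E)-9-(tert-butyldimethylsilyloxy)-3,5,7-trimethylnona-2,6-dienoate
Conditions: (EtO)2P(O)CH2CO2Et, NaH, THF, 0 °C to reflux; minor 2Z isomer removed by chromatography
Reagents that add atoms: triethyl phosphonoacetate CCOC(=O)CP(=O)(OCC)OCC
Why: Horner–Wadsworth–Emmons olefination of the methyl ketone should give mainly the 2E enoate, in which the 3-methyl group (the future exocyclic methylene on C1) is cis to the ester as the vinylketene formation requires; C3 is not touched.

**Step 4**
Reactants: 6 ethyl ester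
Product: 7 (2E,5R,6E)-9-(tert-butyldimethylsilyloxy)-3,5,7-trimethylnona-2,6-dienoic acid
Conditions: LiOH, THF/MeOH/H2O, rt; 1 M HCl to pH 4, 0 °C
Reagents that add atoms: lithium hydroxide [Li+].[OH-]
Why: plain ester saponification, which the primary silyl ether and both alkenes should survive at room temperature.

**Step 5**
Reactants: 7 dienoic acid
Product: 10 (1R,2R,5S,7R)-7-[2-(tert-butyldimethylsilyloxy)ethyl]-2,7-dimethyl-4-methylidenebicyclo[3.1.1]heptan-6-one, via acid chloride 8 (not isolated), via vinylketene 9 (not isolated)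
Conditions: NaH, then (COCl)2, benzene, 0 °C to rt; crude 8 added over 6 h to NEt3, toluene, 110 °C (0.01 M)
Reagents that add atoms: none
Why: γ-dehydrochlorination gives the vinylketene, which should undergo the bridged-mode intramolecular ketene–alkene [2+2] cycloaddition known for geranic-acid-type chlorides (ketene carbonyl carbon C5 to the alkene CH C4, ketene α-carbon C11 to the more substituted C10), suprafacially on the E-alkene so that C10–Me is syn to the C1–C3 bridge, with C3–Me choosing the alkene face that leaves it on the side of the carbonyl bridge and away from C10–Me.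

**Step 6**
Reactants: 10 silyl ether
Product: 11 (1R,2R,5S,7R)-7-(2-hydroxyethyl)-2,7-dimethyl-4-methylidenebicyclo[3.1.1]heptan-6-one
Conditions: TBAF, AcOH, THF, 0 °C to rt
Reagents that add atoms: none
Why: buffered fluoride cleavage of the silyl ether, which should leave the strained ketone and the acid-sensitive exocyclic alkene alone.

**Step 7**
Reactants: 11 alcohol
Product: 12 2-bromo-2-methylpropanoate ester of alcohol 11
Conditions: BrC(CH3)2COBr, pyridine, CH2Cl2, 0 °C
Reagents that add atoms: 2-bromo-2-methylpropanoyl bromide CC(C)(Br)C(Br)=O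
Why: acylation of the primary alcohol hangs the C6–C7 unit on O8 as an ester tether (C7 is the ester carbonyl carbon).

**Step 8**
Reactants: 12 bromo ester
Product: 14 5-hydroxy-1-methylidene-7a-oxa-7a-homolongipinan-7-one, via diiodosamarium enolate 13 (not isolated)
Conditions: SmI2 (2.5 equiv), THF, 0.005 M, slow addition, 0 °C; aq NH4Cl
Reagents that add atoms: none
Why: SmI2-mediated intramolecular Reformatsky reaction, an established route to eight- to fourteen-membered β-hydroxy lactones; the enolate hangs from the C10 arm that points away from the C1–C3 bridge and can reach the C5 carbonyl only from that face, which fixes C5 (C6 anti, OH syn to the bridge).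

**Step 9**
Reactants: 14 hydroxy lactone
Product: 15 methyl oxalate of 14 at the C5 oxygen
Conditions: ClCOCO2Me, DMAP, pyridine, CH2Cl2, 0 °C to rt
Reagents that add atoms: methyl chlorooxoacetate COC(=O)C(Cl)=O
Why: acylation of the tertiary cyclobutanol to its methyl oxalate gives the radical precursor for deoxygenation, and elimination cannot compete because the neighbouring carbons are bridgeheads or quaternary.

**Step 10**
Reactants: 15 oxalate
Product: 16 1-methylidene-7a-oxa-7a-homolongipinan-7-one
Conditions: Bu3SnH, AIBN, toluene, 100 °C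
Reagents that add atoms: none
Why: Barton–McCombie-type radical deoxygenation through the tertiary oxalate; the lactone ring holds C6 on the lower face of the C5 radical, so hydrogen should be delivered syn to the C1–C3 bridge and give the natural C5–H configuration.

**Step 11**
Reactants: 16 lactone
Product: 17 8-hydroxy-N-methoxy-N-methyl-1-methylidene-7,8-secolongipinan-7-amide
Conditions: MeNHOMe·HCl, i-PrMgCl, THF, −20 to 0 °C; aq NH4Cl
Reagents that add atoms: N,O-dimethylhydroxylamine hydrochloride CNOC.Cl
Why: aminolysis of the medium-ring lactone by the magnesium amide (Weinreb amide formation) frees the C8 alcohol and turns C7 into an acyl donor that forms a stable tetrahedral adduct.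

**Step 12**
Reactants: 17 hydroxy amide
Product: 18 8-(N,N-diisopropylcarbamoyloxy)-N-methoxy-N-methyl-1-methylidene-7,8-secolongipinan-7-amide
Conditions: i-Pr2NCOCl, NEt3, DMAP (cat.), CH2Cl2, reflux
Reagents that add atoms: N,N-diisopropylcarbamoyl chloride CC(C)N(C(C)C)C(Cl)=O
Why: carbamoylation of the primary alcohol gives the O-alkyl N,N-diisopropylcarbamate needed for directed enantioselective α-lithiation.

**Step 13**
Reactants: 18 carbamate Weinreb amide
Product: 21 (8S)-8-(N,N-diisopropylcarbamoyloxy)-1-methylidenelongipinan-7-one, via α-lithio carbamate 19 (not isolated), via lithium tetrahedral adduct 20 (not isolated)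
Conditions: s-BuLi (1.4 equiv), (+)-sparteine (1.5 equiv), Et2O, −78 °C, 5 h, then −50 °C; aq NH4Cl, −78 °C to rt
Reagents that add atoms: none
Why: s-BuLi/(+)-sparteine binds the carbamate carbonyl and removes the pro-R hydrogen of C8, giving a configurationally stable, dipole-stabilised α-lithio carbamate that attacks the Weinreb carbonyl C7 with retention to form a chelated tetrahedral adduct, which collapses to the ketone only on quench. The closest known reaction type is the Hoppe sparteine-mediated lithiation–acylation of O-alkyl N,N-diisopropylcarbamates, run here within one molecule. The seven-membered ring (C4, C5, C6, C7, C8, C9, C10) closes in the 7-exo-trig mode, helped by the cis-1,3 arms on the cyclobutane that hold C7 and C8 face to face. The new stereocentre C8 (S) is set by the diamine and not by the substrate, because the two C8 hydrogens are related by the local mirror plane through C5, C6, C9 and C10. The step needs deprotonation at C8 to beat addition of s-BuLi to C7; the neopentyl position of the amide next to quaternary C6 shields the carbonyl and offers no α-hydrogen, and the stable tetrahedral adduct keeps the product from being enolised at C8 before the quench.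

**Step 14**
Reactants: 21 carbamoyloxy ketone
Product: 22 (7S,8S)-8-(N,N-diisopropylcarbamoyloxy)-1-methylidenelongipinan-7-ol
Conditions: (S)-Me-CBS (1.0 equiv), catecholborane, toluene, −78 to −40 °C
Reagents that add atoms: none
Why: Corey–Bakshi–Shibata reduction in which quaternary C6 acts as the large and C8 as the small substituent, so the (S)-oxazaborolidine should deliver hydride to give 7S (trans to the C8 oxygen), while catecholborane spares the exocyclic alkene.

**Step 15**
Reactants: 22 hydroxy carbamate
Product: 23 (7S,8S)-1-methylidenelongipinane-7,8-diol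
Conditions: LiAlH4, THF, reflux; NaOH/H2O work-up
Reagents that add atoms: none
Why: reductive cleavage of the N,N-diisopropylcarbamate, the standard release of the alcohol after carbamate-directed lithiation, which affects no stereocentre.

**Step 16**
Reactants: 23 diol
Product: 25 (7S,8S)-7,8-dihydroxylongipinan-1-one, via ozonide 24 (not isolated)
Conditions: O3, CH2Cl2, −78 °C; Me2S, −78 °C to rt
Reagents that add atoms: ozone [O-][O+]=O
Why: ozonolysis of the 1,1-disubstituted alkene unmasks the C1 ketone carried since the cycloaddition, and the secondary alcohols are inert at −78 °C.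

**Step 17**
Reactants: 25 dihydroxy ketone; 26 angelic acid [(2Z)-2-methylbut-2-enoic acid]
Product: 27 (3R,4S,5S,7S,8S,10R,11R)-7,8-bis[(2Z)-2-methylbut-2-enoyloxy]longipinan-1-one
Conditions: 26 (6 equiv), 2,4,6-Cl3C6H2COCl, NEt3, toluene, rt; then 25, 80 °C (no DMAP)
Reagents that add atoms: none
Why: Yamaguchi-type esterification through the mixed anhydride without a nucleophilic catalyst, the variant that should acylate hindered secondary alcohols with angelic acid without Z-to-E isomerisation to the tiglate, and under which the C1 ketone needs no protection.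

**Compound list**

1 | tert-butyl(but-3-yn-1-yloxy)dimethylsilane | C#CCCO[Si](C)(C)C(C)(C)C | starting material
2 | dimethyl[(1E)-4-(tert-butyldimethylsilyloxy)-2-methylbut-1-enyl]alane | CC(C)(C)[Si](C)(C)OCC/C(C)=C/[Al](C)C | intermediate (not isolated)
3 | tert-butyldimethyl{[(3E)-3-methyl-4-(4,4,5,5-tetramethyl-1,3,2-dioxaborolan-2-yl)but-3-en-1-yl]oxy}silane | CC(C)(C)[Si](C)(C)OCC/C(C)=C/B1OC(C)(C)C(C)(C)O1 | intermediate
4 | (E)-pent-3-en-2-one | C/C=C/C(C)=O | starting material
5 | (4R,5E)-8-(tert-butyldimethylsilyloxy)-4,6-dimethyloct-5-en-2-one | CC(=O)C[C@@H](C)/C=C(\C)CCO[Si](C)(C)C(C)(C)C | intermediate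
6 | ethyl (2E,5R,6E)-9-(tert-butyldimethylsilyloxy)-3,5,7-trimethylnona-2,6-dienoate | CCOC(=O)/C=C(\C)C[C@@H](C)/C=C(\C)CCO[Si](C)(C)C(C)(C)C | intermediate
7 | (2E,5R,6E)-9-(tert-butyldimethylsilyloxy)-3,5,7-trimethylnona-2,6-dienoic acid | OC(=O)/C=C(\C)C[C@@H](C)/C=C(\C)CCO[Si](C)(C)C(C)(C)C | intermediate
8 | acid chloride of 7 | ClC(=O)/C=C(\C)C[C@@H](C)/C=C(\C)CCO[Si](C)(C)C(C)(C)C | intermediate (not isolated)
9 | (5R,6E)-9-(tert-butyldimethylsilyloxy)-5,7-dimethyl-3-methylidenenona-1,6-dien-1-one (vinylketene) | O=C=CC(=C)C[C@@H](C)/C=C(\C)CCO[Si](C)(C)C(C)(C)C | intermediate (not isolated)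
10 | (1R,2R,5S,7R)-7-[2-(tert-butyldimethylsilyloxy)ethyl]-2,7-dimethyl-4-methylidenebicyclo[3.1.1]heptan-6-one (7-Me syn to the three-carbon bridge, 2-Me on the side of the carbonyl bridge) | CC(C)(C)[Si](C)(C)OCC[C@]1(C)[C@@H]2C(=O)[C@H]1C(=C)C[C@H]2C | intermediate
11 | (1R,2R,5S,7R)-7-(2-hydroxyethyl)-2,7-dimethyl-4-methylidenebicyclo[3.1.1]heptan-6-one | OCC[C@]1(C)[C@@H]2C(=O)[C@H]1C(=C)C[C@H]2C | intermediate
12 | 2-bromo-2-methylpropanoate ester of alcohol 11 | CC(C)(Br)C(=O)OCC[C@]1(C)[C@@H]2C(=O)[C@H]1C(=C)C[C@H]2C | intermediate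
13 | diiodosamarium ester enolate derived from 12 | CC(C)=C(O[Sm](I)I)OCC[C@]1(C)[C@@H]2C(=O)[C@H]1C(=C)C[C@H]2C | intermediate (not isolated)
14 | 5-hydroxy-1-methylidene-7a-oxa-7a-homolongipinan-7-one (eight-membered lactone, ring oxygen between C7 and C8, C5–OH syn to the C1–C3 bridge) | O=C1OCC[C@]2(C)[C@@H]3[C@@](O)([C@H]2C(=C)C[C@H]3C)C1(C)C | intermediate
15 | methyl oxalate of 14 at the C5 oxygen | O=C1OCC[C@]2(C)[C@@H]3[C@@](OC(=O)C(=O)OC)([C@H]2C(=C)C[C@H]3C)C1(C)C | intermediate
16 | 1-methylidene-7a-oxa-7a-homolongipinan-7-one | O=C1OCC[C@]2(C)[C@@H]3[C@@H]([C@H]2C(=C)C[C@H]3C)C1(C)C | intermediate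
17 | 8-hydroxy-N-methoxy-N-methyl-1-methylidene-7,8-secolongipinan-7-amide | OCC[C@]1(C)[C@@H]2[C@@H]([C@H]1C(=C)C[C@H]2C)C(C)(C)C(=O)N(C)OC | intermediate
18 | 8-(N,N-diisopropylcarbamoyloxy)-N-methoxy-N-methyl-1-methylidene-7,8-secolongipinan-7-amide | CC(C)N(C(C)C)C(=O)OCC[C@]1(C)[C@@H]2[C@@H]([C@H]1C(=C)C[C@H]2C)C(C)(C)C(=O)N(C)OC | intermediate
19 | (8R)-8-lithio derivative of 18 | CC(C)N(C(C)C)C(=O)O[C@H]([Li])C[C@]1(C)[C@@H]2[C@@H]([C@H]1C(=C)C[C@H]2C)C(C)(C)C(=O)N(C)OC | intermediate (not isolated)
20 | lithium alkoxide of the cyclic N-methoxy-N-methyl hemiaminal at C7 (C7 configuration not defined) | CC(C)N(C(C)C)C(=O)O[C@H]1C[C@]2(C)[C@@H]3[C@@H]([C@H]2C(=C)C[C@H]3C)C(C)(C)C1(O[Li])N(C)OC | intermediate (not isolated)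
21 | (8S)-8-(N,N-diisopropylcarbamoyloxy)-1-methylidenelongipinan-7-one | CC(C)N(C(C)C)C(=O)O[C@H]1C[C@]2(C)[C@@H]3[C@@H]([C@H]2C(=C)C[C@H]3C)C(C)(C)C1=O | intermediate
22 | (7S,8S)-8-(N,N-diisopropylcarbamoyloxy)-1-methylidenelongipinan-7-ol | CC(C)N(C(C)C)C(=O)O[C@H]1C[C@]2(C)[C@@H]3[C@@H]([C@H]2C(=C)C[C@H]3C)C(C)(C)[C@@H]1O | intermediate
23 | (7S,8S)-1-methylidenelongipinane-7,8-diol | O[C@H]1C[C@]2(C)[C@@H]3[C@@H]([C@H]2C(=C)C[C@H]3C)C(C)(C)[C@@H]1O | intermediate
24 | spiro-1,2,4-trioxolane (ozonide) of 23 at C1 | O[C@H]1C[C@]2(C)[C@@H]3[C@@H]([C@H]2C4(OOCO4)C[C@H]3C)C(C)(C)[C@@H]1O | intermediate (not isolated)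
25 | (7S,8S)-7,8-dihydroxylongipinan-1-one | O[C@H]1C[C@]2(C)[C@@H]3[C@@H]([C@H]2C(=O)C[C@H]3C)C(C)(C)[C@@H]1O | intermediate
26 | angelic acid, (2Z)-2-methylbut-2-enoic acid | C/C=C(/C)C(=O)O | starting material
27 | (3R,4S,5S,7S,8S,10R,11R)-7,8-bis[(2Z)-2-methylbut-2-enoyloxy]longipinan-1-one | C/C=C(/C)C(=O)O[C@H]1C[C@]2(C)[C@@H]3[C@@H]([C@H]2C(=O)C[C@H]3C)C(C)(C)[C@@H]1OC(=O)/C(C)=C\C | target

**Step count**

Total: 17 steps. Longest linear sequence: 17 steps (1 to 27); 4 and 26 enter as purchased building blocks.

**Steps most likely to fail**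

Step 13. The base may add to the Weinreb carbonyl or fragment its N–O bond faster than it removes the C8 proton, or the lithiated carbamate may lose configuration before it closes the ring. The fallback sets out from lactone 16. Reduction with LiAlH4 would give the diol 2-[7-(2-hydroxyethyl)-2,7-dimethyl-4-methylidenebicyclo[3.1.1]heptan-6-yl]-2-methylpropan-1-ol F1, and Swern oxidation the dialdehyde 2-[2,7-dimethyl-4-methylidene-7-(2-oxoethyl)bicyclo[3.1.1]heptan-6-yl]-2-methylpropanal F2. Reductive pinacol cyclisation with Cp2TiPh (trivalent titanium, generated from Cp2TiCl2, i-PrMgCl and PhMgBr; THF, −78 °C to rt), a reagent that favours trans-1,2-diols in ring-closing couplings of dialdehydes, would still form C7–C8 as the ring-closing bond. The cage cannot bias the two trans arrangements, so diol 23 would have to be separated by chromatography from (7R,8R)-1-methylidenelongipinane-7,8-diol F3. The route is rejoined at 23.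

Step 5. At 110 °C the amine may remove a C2 proton instead of a methyl proton, the ketene may oligomerise, or the C3 methyl group may discriminate poorly between the two alkene faces. The fallback sets out from ester 6. Deconjugative protonation (LDA, THF/DMPU, −78 °C; AcOH quench) would move the double bond and give ethyl (5R,6E)-9-(tert-butyldimethylsilyloxy)-5,7-dimethyl-3-methylidenenon-6-enoate F4. LiOH at 0 °C would give (5R,6E)-9-(tert-butyldimethylsilyloxy)-5,7-dimethyl-3-methylidenenon-6-enoic acid F5, and NaH/(COCl)2 its acid chloride F6. From F6, NEt3 should generate vinylketene 9 by simple α-dehydrochlorination at 25–40 °C, without regiochemical ambiguity and at a temperature where face selection should be sharper. Cycloaddition returns to 10.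

Step 8. The enolate may be protonated or may react between molecules faster than it closes the eight-membered ring. The fallback sets out from silyl ether 10 and gives up the tether. Aldol addition of the lithium enolate of N-methoxy-N,2-dimethylpropanamide (LDA, THF, −78 °C) is expected to enter anti to the C1–C3 bridge and give 2-{7-[2-(tert-butyldimethylsilyloxy)ethyl]-6-hydroxy-2,7-dimethyl-4-methylidenebicyclo[3.1.1]heptan-6-yl}-N-methoxy-N,2-dimethylpropanamide F7. ClCOCO2Me/DMAP would give its methyl oxalate F8, and Bu3SnH/AIBN the deoxygenated silyl ether of 17 F9, the bulky C6 group staying anti while hydrogen adds syn. TBAF then gives 17, where the route is rejoined. In this variant C5 is controlled by the cage alone, which is less secure than the tether.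

**Further compounds**

F1 | step 13 | 2-[7-(2-hydroxyethyl)-2,7-dimethyl-4-methylidenebicyclo[3.1.1]heptan-6-yl]-2-methylpropan-1-ol | OCC[C@]1(C)[C@@H]2[C@@H]([C@H]1C(=C)C[C@H]2C)C(C)(C)CO
F2 | step 13 | 2-[2,7-dimethyl-4-methylidene-7-(2-oxoethyl)bicyclo[3.1.1]heptan-6-yl]-2-methylpropanal | O=CC[C@]1(C)[C@@H]2[C@@H]([C@H]1C(=C)C[C@H]2C)C(C)(C)C=O
F3 | step 13 | (7R,8R)-1-methylidenelongipinane-7,8-diol | O[C@@H]1C[C@]2(C)[C@@H]3[C@@H]([C@H]2C(=C)C[C@H]3C)C(C)(C)[C@H]1O
F4 | step 5 | ethyl (5R,6E)-9-(tert-butyldimethylsilyloxy)-5,7-dimethyl-3-methylidenenon-6-enoate | CCOC(=O)CC(=C)C[C@@H](C)/C=C(\C)CCO[Si](C)(C)C(C)(C)C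
F5 | step 5 | (5R,6E)-9-(tert-butyldimethylsilyloxy)-5,7-dimethyl-3-methylidenenon-6-enoic acid | OC(=O)CC(=C)C[C@@H](C)/C=C(\C)CCO[Si](C)(C)C(C)(C)C
F6 | step 5 | acid chloride of F5 | ClC(=O)CC(=C)C[C@@H](C)/C=C(\C)CCO[Si](C)(C)C(C)(C)C
F7 | step 8 | 2-{7-[2-(tert-butyldimethylsilyloxy)ethyl]-6-hydroxy-2,7-dimethyl-4-methylidenebicyclo[3.1.1]heptan-6-yl}-N-methoxy-N,2-dimethylpropanamide | CC(C)(C)[Si](C)(C)OCC[C@]1(C)[C@@H]2[C@@](O)([C@H]1C(=C)C[C@H]2C)C(C)(C)C(=O)N(C)OC
F8 | step 8 | methyl oxalate of F7 | CC(C)(C)[Si](C)(C)OCC[C@]1(C)[C@@H]2[C@@](OC(=O)C(=O)OC)([C@H]1C(=C)C[C@H]2C)C(C)(C)C(=O)N(C)OC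
F9 | step 8 | tert-butyldimethylsilyl ether of 17 | CC(C)(C)[Si](C)(C)OCC[C@]1(C)[C@@H]2[C@@H]([C@H]1C(=C)C[C@H]2C)C(C)(C)C(=O)N(C)OC
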